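**Plan**

- Retrosynthetic cuts, in order: the O–benzyl bond on the 6-oxygen, the O1–C2 bond of pyranone ring C, the C3–C1' bond joining ring C to ring B (undone as a 1,2-aryl shift back to a chalcone), the chalcone Cα=Cβ bond, the benzyl ether of the ketone building block, and the C5–O bond of the acetophenone.
- Enabling feature: ring B sits on C3, next to the C4 carbonyl that is bonded to ring A through C4a, and C2 is at the aldehyde oxidation level. This aryl–CO–CH(aryl)–CH(OR)2 array is what a shift of ring B from Cβ to Cα of the chalcone unit C(=O)–Cα=Cβ–aryl delivers.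
- Forward order: ring A is hydroxylated and capped, the three-carbon chain and ring B are joined by Claisen–Schmidt condensation, ring B is moved with Tl(NO3)3 in methanol, ring C (the only ring made) is closed with acid, and the benzyl group is removed last.
- Stereochemistry: the target has no stereocentre. The (E)-alkene of the chalcone is the thermodynamic condensation product, and the single stereocentre made in the key step is racemic and is lost when the C2=C3 bond forms.

Key step: step 4

**Step 1**
Reactants: 1 paeonol, 1-(2-hydroxy-4-methoxyphenyl)ethanone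
Product: 3 1-(2,5-dihydroxy-4-methoxyphenyl)ethanone, via aryl sulfate potassium salt 2 (not isolated)
Conditions: K2S2O8, aq. KOH, 15–20 °C, 24 h; then conc. HCl, 90 °C
Reagents that add atoms: potassium peroxodisulfate, [K+].[K+].[O-]S(=O)(=O)OOS(=O)(=O)[O-]
Why: Elbs persulfate oxidation, in which the phenolate of 1 attacks a peroxide oxygen of peroxodisulfate through C5 (para to the phenol oxygen and ortho to the methoxy group) and the aryl sulfate 2 is then hydrolysed by hot acid to the hydroquinone, a conversion known for this ketone.

**Step 2**
Reactants: 3 1-(2,5-dihydroxy-4-methoxyphenyl)ethanone; 4 benzyl bromide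
Product: 5 1-[5-(benzyloxy)-2-hydroxy-4-methoxyphenyl]ethanone
Conditions: BnBr (1.05 equiv), K2CO3 (1.1 equiv), acetone, reflux
Reagents that add atoms: none
Why: Williamson ether synthesis that should stop at the 5-ether, because the 2-hydroxyl is held in a hydrogen bond to the acetyl carbonyl and is much less nucleophilic under mild carbonate conditions.

**Step 3**
Reactants: 5 1-[5-(benzyloxy)-2-hydroxy-4-methoxyphenyl]ethanone; 6 3,4,5-trimethoxybenzaldehyde
Product: 7 (E)-1-[5-(benzyloxy)-2-hydroxy-4-methoxyphenyl]-3-(3,4,5-trimethoxyphenyl)prop-2-en-1-one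
Conditions: 50% aq. KOH, EtOH, rt; then dilute HCl to pH 3
Reagents that add atoms: none
Why: Claisen–Schmidt condensation of the methyl ketone enolate with a non-enolisable aldehyde, the aldol losing water to the conjugated enone with the thermodynamically favoured (E)-geometry, a standard preparation of 2'-hydroxychalcones.

**Step 4**
Reactants: 7 (E)-1-[5-(benzyloxy)-2-hydroxy-4-methoxyphenyl]-3-(3,4,5-trimethoxyphenyl)prop-2-en-1-one
Product: 8 1-[5-(benzyloxy)-2-hydroxy-4-methoxyphenyl]-3,3-dimethoxy-2-(3,4,5-trimethoxyphenyl)propan-1-one (racemic)
Conditions: Tl(NO3)3·3H2O (1.1 equiv), MeOH–HC(OMe)3 3:1, 0 °C to rt, dark; filter off TlNO3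
Reagents that add atoms: methanol, CO
Why: Trivalent thallium adds as an electrophile to the alpha carbon of the enone while methanol adds to the benzylic carbon, and the weak C–Tl bond then ionises with loss of monovalent thallium (TlNO3) as ring B shifts from the benzylic to the alpha carbon through a bridged phenonium ion, leaving a methoxy-stabilised oxocarbenium ion that a second methanol traps as the dimethyl acetal. The closest known reaction type is the Tl(NO3)3-mediated oxidative rearrangement of 2'-hydroxychalcones to 1,2-diaryl-3,3-dimethoxypropan-1-ones, an oxidative 1,2-aryl migration. The step forms one skeletal bond, the future C3–C1' bond, and closes no ring. The alpha carbon becomes a stereocentre with no controlling element, so 8 is expected as a racemate, which is of no consequence because this centre is flattened in step 5. The selectivity needed is aryl migration in preference to solvent capture without migration, attack by the 2'-hydroxyl and oxidation of ring A; the three donor methoxy groups of ring B (the para one above all) supply the migratory aptitude, the 2'-hydroxyl is hydrogen-bonded to the carbonyl on an acyl-deactivated ring, and the benzyl group keeps the 5'-oxygen from giving a quinone. The orthoformate takes up the water of the hydrated salt so that the acetal and not the free aldehyde is obtained.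

**Step 5**
Reactants: 8 1-[5-(benzyloxy)-2-hydroxy-4-methoxyphenyl]-3,3-dimethoxy-2-(3,4,5-trimethoxyphenyl)propan-1-one
Product: 10 6-(benzyloxy)-7-methoxy-3-(3,4,5-trimethoxyphenyl)-4H-chromen-4-one, via 2-methoxyisoflavanone 9 (not isolated)
Conditions: 10% aq. HCl, MeOH, reflux
Reagents that add atoms: none
Why: Acid-catalysed transacetalisation and elimination, in which the acetal ionises to an oxocarbenium ion that the 2'-hydroxyl captures in a 6-exo closure to the cyclic acetal 9, and loss of the second methanol gives the C2=C3 bond conjugated with the C4 carbonyl, the benzyl ether being stable to dilute methanolic HCl.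

**Step 6**
Reactants: 10 6-(benzyloxy)-7-methoxy-3-(3,4,5-trimethoxyphenyl)-4H-chromen-4-one
Product: 11 6-hydroxy-7-methoxy-3-(3,4,5-trimethoxyphenyl)-4H-chromen-4-one
Conditions: H2 (1 atm), 10% Pd/C, EtOAc–MeOH, rt, stopped after one equivalent of H2
Reagents that add atoms: none
Why: Catalytic hydrogenolysis of a benzyl aryl ether over Pd/C, which is expected to be much faster than hydrogenation of the vinylogous-ester C2=C3 bond of the chromenone, so the aryl methyl ethers and ring C should remain untouched.

**Compound list**

1 | paeonol, 1-(2-hydroxy-4-methoxyphenyl)ethanone | CC(=O)c1ccc(OC)cc1O | starting material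
2 | potassium 5-acetyl-4-hydroxy-2-methoxyphenyl sulfate (aryl sulfate potassium salt) | CC(=O)c1cc(OS(=O)(=O)[O-])c(OC)cc1O.[K+] | intermediate (not isolated)
3 | 1-(2,5-dihydroxy-4-methoxyphenyl)ethanone | CC(=O)c1cc(O)c(OC)cc1O | intermediate
4 | benzyl bromide | BrCc1ccccc1 | starting material
5 | 1-[5-(benzyloxy)-2-hydroxy-4-methoxyphenyl]ethanone | CC(=O)c1cc(OCc2ccccc2)c(OC)cc1O | intermediate
6 | 3,4,5-trimethoxybenzaldehyde | COc1cc(C=O)cc(OC)c1OC | starting material
7 | (E)-1-[5-(benzyloxy)-2-hydroxy-4-methoxyphenyl]-3-(3,4,5-trimethoxyphenyl)prop-2-en-1-one | COc1cc(O)c(C(=O)/C=C/c2cc(OC)c(OC)c(OC)c2)cc1OCc1ccccc1 | intermediate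
8 | 1-[5-(benzyloxy)-2-hydroxy-4-methoxyphenyl]-3,3-dimethoxy-2-(3,4,5-trimethoxyphenyl)propan-1-one (racemic, one enantiomer drawn) | COC(OC)[C@@H](c1cc(OC)c(OC)c(OC)c1)C(=O)c1cc(OCc2ccccc2)c(OC)cc1O | intermediate
9 | 6-(benzyloxy)-2,7-dimethoxy-3-(3,4,5-trimethoxyphenyl)-2,3-dihydro-4H-chromen-4-one (2-methoxyisoflavanone; racemic mixture of C2 epimers, centres left unspecified) | COC1Oc2cc(OC)c(OCc3ccccc3)cc2C(=O)C1c1cc(OC)c(OC)c(OC)c1 | intermediate (not isolated)
10 | 6-(benzyloxy)-7-methoxy-3-(3,4,5-trimethoxyphenyl)-4H-chromen-4-one | COc1cc2occ(-c3cc(OC)c(OC)c(OC)c3)c(=O)c2cc1OCc1ccccc1 | intermediate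
11 | 6-hydroxy-7-methoxy-3-(3,4,5-trimethoxyphenyl)-4H-chromen-4-one | COc1cc2occ(-c3cc(OC)c(OC)c(OC)c3)c(=O)c2cc1O | target

**Step count and risks**

Total step count: 6. Longest linear sequence: 6 steps, from 1 to 11; 4 and 6 are bought.

Steps most likely to fail:

Step 4. The aryl shift may be outrun by solvolysis of the organothallium adduct without migration or by attack of the 2'-hydroxyl (aurone-type closure). The 4-methoxy group of ring B is twisted by its two neighbours, which lowers the migratory aptitude. Trivalent thallium may also oxidise the p-alkoxyphenol of ring A. The fallback builds ring C first and attaches ring B by cross-coupling. It sets out from 5, which would be heated with N,N-dimethylformamide dimethyl acetal at 95 °C to give (E)-1-[5-(benzyloxy)-2-hydroxy-4-methoxyphenyl]-3-(dimethylamino)prop-2-en-1-one F1. Iodine (I2) in methanol at rt should then close and iodinate the ring to give 6-(benzyloxy)-3-iodo-7-methoxy-4H-chromen-4-one F2. Suzuki–Miyaura coupling of F2 with 3,4,5-trimethoxyphenylboronic acid (Pd(PPh3)4, a zerovalent palladium complex, Na2CO3, DME–H2O, 80 °C) should give 10, where the route is rejoined before step 6.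

Step 1. Persulfate may over-oxidise the electron-rich phenolate to coloured polymeric material, and conversion is typically incomplete in Elbs oxidations. The fallback acylates an existing hydroquinone instead of oxidising a phenol. It carries over no numbered compound: commercial 2-methoxyhydroquinone (2-methoxybenzene-1,4-diol, COc1cc(O)ccc1O) replaces 1. Friedel–Crafts C-acetylation with acetic acid and BF3·OEt2 at 90 °C, directed para to the methoxy group and ortho to a hydroxyl, should give 3 directly, where the route is rejoined before step 2. This detour makes no compound outside the compound list (F0).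

Step 6. Hydrogen uptake may continue past ether cleavage into the C2=C3 bond of ring C and give the isoflavanone. The fallback uses hydrogen before that double bond exists. It sets out from 8, which would be hydrogenolysed (H2, Pd/C, EtOAc, rt, under argon on work-up) to 1-(2,5-dihydroxy-4-methoxyphenyl)-3,3-dimethoxy-2-(3,4,5-trimethoxyphenyl)propan-1-one F3. Without isolation, refluxing methanolic HCl should close ring C through 6-hydroxy-2,7-dimethoxy-3-(3,4,5-trimethoxyphenyl)-2,3-dihydro-4H-chromen-4-one F4 and eliminate methanol, so that the route is rejoined at 11.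

**Further compounds**

F1 | step 4 | (E)-1-[5-(benzyloxy)-2-hydroxy-4-methoxyphenyl]-3-(dimethylamino)prop-2-en-1-one | CN(C)/C=C/C(=O)c1cc(OCc2ccccc2)c(OC)cc1O
F2 | step 4 | 6-(benzyloxy)-3-iodo-7-methoxy-4H-chromen-4-one | COc1cc2occ(I)c(=O)c2cc1OCc1ccccc1
F0 | step 1 | none | none
F3 | step 6 | 1-(2,5-dihydroxy-4-methoxyphenyl)-3,3-dimethoxy-2-(3,4,5-trimethoxyphenyl)propan-1-one (racemic, one enantiomer drawn) | COC(OC)[C@@H](c1cc(OC)c(OC)c(OC)c1)C(=O)c1cc(O)c(OC)cc1O
F4 | step 6 | 6-hydroxy-2,7-dimethoxy-3-(3,4,5-trimethoxyphenyl)-2,3-dihydro-4H-chromen-4-one (racemic mixture of C2 epimers, not isolated) | COC1Oc2cc(OC)c(O)cc2C(=O)C1c1cc(OC)c(OC)c(OC)c1
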